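Readings and results were generated by integration with made-up constants, and the scatter is random.

Start from the leftover. In the winter run, averaged over its readings, left-handed substrate stands at 89.7 % of its own charge. Its left-handed product reads 4.7 % at 0.833 d and 5.0 % at 5.00 d, a difference of 0.3 percentage points against a scatter of 0.5 points, so read this run as a plateau.

the same everywhere: added ligand 0.13 mM
- dawn: left-handed substrate 0.20 M; right-handed substrate 0.20 M; partner 1.1 equiv; free catalyst 0.05 mol%; run made earlier
- winter: left-handed substrate 0.20 M; right-handed substrate 0.20 M; partner 1.1 equiv; free catalyst 0.075 mol%; run made earlier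
- spring: left-handed substrate 0.40 M; right-handed substrate 0.40 M; partner 1.1 equiv; free catalyst 0.1 mol%; run made earlier
- flask: left-handed substrate 0.20 M; right-handed substrate 0.20 M; partner 1.10 equiv; free catalyst 0.1 mol%; time 4.0 d

| run | time / d | left-handed substrate / % | right-handed substrate / % | left-handed product / % |
|---|---|---|---|---|
| dawn | 0.417 | 47.8 | 50.1 | 2.7 |
| dawn | 0.625 | 46.7 | 49.5 | 3.2 |
| dawn | 1.04 | 46.3 | 49.9 | 3.5 |
| dawn | 1.67 | 46.4 | 49.0 | 3.1 |
| dawn | 3.00 | 47.1 | 49.7 | 3.3 |
| dawn | 5.00 | 46.6 | 49.4 | 3.9 |
| winter | 0.833 | 44.8 | 48.8 | 4.7 |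
| winter | 1.67 | 46.5 | 49.6 | 5.0 |
| winter | 2.50 | 44.8 | 50.2 | 4.9 |
| winter | 3.00 | 44.2 | 49.6 | 5.1 |
| winter | 4.00 | 44.6 | 49.8 | 5.3 |
| winter | 5.00 | 44.1 | 50.0 | 5.0 |
| spring | 0.417 | 38.4 | 48.5 | 10.2 |
| spring | 1.25 | 39.2 | 47.9 | 11.5 |
| spring | 2.00 | 38.3 | 48.4 | 11.0 |
| spring | 3.00 | 39.0 | 48.5 | 10.7 |
| spring | 5.00 | 38.7 | 49.1 | 11.3 |

(scatter of a reading: 0.5 percentage points)

1. part of the left-handed substrate and right-handed substrate charged together that has reacted at 4.0 d
2. excess of left-handed product over right-handed product in the product at 4.0 d
3. excess of right-handed substrate over left-handed substrate among what is left of the two at 4.0 d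

- free catalyst is single-handed; left-handed substrate and right-handed substrate are mirror images of each other, charged as a racemate, each of them at the stated concentration
- what was read earlier has a scatter of 0.5 percentage points, one standard deviation
- an excess is the difference of the two amounts in percent of their sum
- an excess is below zero if the other one leads

Winter is the neighbour of this flask: it has the same substrate and partner charges, but less catalyst, 0.075 mol% against 0.1 mol%. Carry one number between them, the plateau number N: minus the natural logarithm of the fraction of left-handed substrate left, divided by the catalyst concentration, at 1.1 equiv of partner. Winter gives N = 0.727 mM⁻¹. The asked time lies later than winter's first reading, so take the flask at its plateau. With 0.200 mM of catalyst, N leaves 86.5 % of the left-handed substrate, a loss of 13.5 %.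

The forecast also takes the loss as “proportional to catalyst concentration” and arrives at a loss of 12.5 % of the left-handed substrate, against 13.5 % here. It gives 6.9 % reacted, a product excess of 81 % and a substrate excess of 6 %.

The flask gives 7.32 %, 82.2 % and 6.47 %.

    free catalyst + left-handed substrate ⇌ catalyst intermediate A (K = 9.30 M⁻¹, k = 50.0 M⁻¹ min⁻¹)
    free catalyst + right-handed substrate ⇌ catalyst intermediate B (K = 4.50 M⁻¹, k = 200 M⁻¹ min⁻¹)
    partner + catalyst intermediate A → free catalyst + left-handed product (k = 8.50 M⁻¹ min⁻¹)
    partner + catalyst intermediate B → free catalyst + right-handed product (k = 1.40 M⁻¹ min⁻¹)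
    2 partner → homo dimer (k = 0.00550 M⁻¹ min⁻¹)
    free catalyst + added ligand ⇌ idle complex, settled at all times (K = 9600 M⁻¹)
    partner → decomposed reagent (k = 0.00320 min⁻¹)

The flask keeps 87 % of its left-handed substrate unbound, so its N is 0.714 mM⁻¹. A further flask with 2.80 equiv of partner, its other charges as in this flask, keeps 77 %, so its N is 1.31 mM⁻¹, higher, and N belongs to 1.1 equiv. In the flask, partner passed into decomposed reagent with the midpoint of that turnover at 0.104 d, while free catalyst and left-handed substrate formed catalyst intermediate A with their midpoint at 0.108 d. By 2.00 d partner, the limiting reagent, stood in the flask at 0 % and left-handed product at 6.64 %, and at 40.0 d left-handed product still stands at 6.64 %, with free catalyst at 22.9 % of the catalyst charged.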